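**Strategy**

Broussonol A is cut across ring A at C7–C8 and C5–C6, so that C6 and C7 derive from an acetyl unit, C5 from an ester on the pyranone (ring C) and C8 from a pyranone-bound methylene that already carries the 1,1-dimethylallyl group. The key step exploits the 1,3-relationship of the C5 and C7 hydroxyls of ring A fused at C4a–C8a: one base-mediated operation acetylates the C8 carbanion and closes ring A by Claisen condensation, giving the 5,7-diol with no C6/C8 ambiguity. Its precursor is a fully substituted 4-pyranone bearing the chromene ring B at C2, a MOM-protected 3-oxygen, the ester and the 2,2-dimethylbut-3-enyl chain.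

Key step: step 11

Remarks on the chemistry:
- The target has no stereocentre. The sp3 centres in 10, 11, 14 and 17 are enolisable or short-lived, are carried as mixtures and are gone after step 11.
- Compound 15 is named with IUPAC pyranone locants (ester on C3, aryl on C6). Its ring-bound methylene carbon becomes flavone C8 and its ester carbon becomes C5.
- Ring B is taken from 3,4-dihydroxybenzaldehyde because its two hydroxyls differ strongly in acidity. This places the chromene oxygen para to the future C2 attachment without ambiguity.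

**Route**

Step 1
Reactants: 1 3,4-dihydroxybenzaldehyde; 2 3-chloro-3-methylbut-1-yne
Product: 3 3-hydroxy-4-[(2-methylbut-3-yn-2-yl)oxy]benzaldehyde
Conditions: CuCl2·2H2O (cat.), DBU (1.0 equiv), MeCN, 0 °C, argon
Reagents that add atoms: none
Why: Copper-catalysed O-propargylation of a phenol (Williamson-type etherification): with one equivalent of DBU only the 4-OH, para to the formyl group and several pKa units more acidic than the 3-OH, is ionised and alkylated, and the low temperature keeps the free 3-OH from adding to the alkyne.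

Step 2
Reactants: 3 3-hydroxy-4-[(2-methylbut-3-yn-2-yl)oxy]benzaldehyde
Product: 4 3-(methoxymethoxy)-4-[(2-methylbut-3-yn-2-yl)oxy]benzaldehyde
Conditions: MOMCl, i-Pr2NEt, CH2Cl2, 0 °C to rt
Reagents that add atoms: chloromethyl methyl ether, COCCl
Why: Standard MOM ether formation on the remaining phenol (O-alkylation with an α-chloro ether and a hindered amine), which also removes the nucleophilic ortho-hydroxyl before the thermal step.

Step 3
Reactants: 4 3-(methoxymethoxy)-4-[(2-methylbut-3-yn-2-yl)oxy]benzaldehyde
Product: 5 8-(methoxymethoxy)-2,2-dimethyl-2H-chromene-6-carbaldehyde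
Conditions: N,N-diethylaniline, 190 °C
Reagents that add atoms: none
Why: Thermal aryl propargyl ether Claisen rearrangement to C5, the only free ortho position, followed in the same cascade by 1,5-hydrogen shift and 6π-oxa-electrocyclisation, the classical route from aryl 1,1-dimethylpropargyl ethers to 2,2-dimethyl-2H-chromenes; the MOM ether and the aldehyde are inert in the hot basic medium.

Step 4
Reactants: 6 methyl glycolate
Product: 7 methyl 2-(methoxymethoxy)acetate
Conditions: MOMCl, i-Pr2NEt, CH2Cl2, 0 °C to rt
Reagents that add atoms: chloromethyl methyl ether, COCCl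
Why: MOM protection of a primary alcohol under mild basic conditions; the ester is untouched.

Step 5
Reactants: 7 methyl 2-(methoxymethoxy)acetate; 8 methyl acetate
Product: 9 methyl 4-(methoxymethoxy)-3-oxobutanoate
Conditions: LiN(i-Pr)2 (LDA, 2.2 equiv), 8 (2.2 equiv), THF, −78 °C; then 7, −78 to −40 °C; aq. NH4Cl
Reagents that add atoms: none
Why: Crossed Claisen condensation: the preformed lithium enolate of methyl acetate adds to the inductively activated alkoxyacetate, and the β-keto ester is protected from a second addition as its enolate, for which the second equivalent of enolate is supplied.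

Step 6
Reactants: 9 methyl 4-(methoxymethoxy)-3-oxobutanoate; 5 8-(methoxymethoxy)-2,2-dimethyl-2H-chromene-6-carbaldehyde
Product: 10 methyl 5-hydroxy-4-(methoxymethoxy)-5-[8-(methoxymethoxy)-2,2-dimethyl-2H-chromen-6-yl]-3-oxopentanoate (syn/anti mixture, racemic)
Conditions: 9, LiN(i-Pr)2 (LDA, 2.1 equiv), THF, −78 to −20 °C; then 5, −78 °C; aq. NH4Cl
Reagents that add atoms: none
Why: Aldol addition of a β-keto ester dianion, which reacts at its terminal γ-carbon, to the aldehyde; the two new stereocentres form without control and both are erased later (the carbinol in step 7, the C4 centre in step 10).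

Step 7
Reactants: 10 methyl 5-hydroxy-4-(methoxymethoxy)-5-[8-(methoxymethoxy)-2,2-dimethyl-2H-chromen-6-yl]-3-oxopentanoate
Product: 11 methyl 4-(methoxymethoxy)-5-[8-(methoxymethoxy)-2,2-dimethyl-2H-chromen-6-yl]-3,5-dioxopentanoate (racemic at C4, largely enolised)
Conditions: Dess–Martin periodinane, CH2Cl2, 0 °C to rt
Reagents that add atoms: none
Why: Dess–Martin oxidation of the benzylic secondary alcohol to the aryl ketone under mild, nearly neutral conditions that leave the MOM ethers, the chromene alkene and the β-keto ester alone.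

Step 8
Reactants: 12 3,3-dimethylpent-4-enoic acid
Product: 13 3,3-dimethylpent-4-enoyl chloride
Conditions: (COCl)2, DMF (cat.), CH2Cl2, 0 °C to rt
Reagents that add atoms: oxalyl chloride, O=C(Cl)C(=O)Cl
Why: Acid chloride formation with oxalyl chloride and catalytic DMF (Vilsmeier-type activation); the monosubstituted alkene next to a quaternary carbon does not add HCl under these conditions.

Step 9
Reactants: 11 methyl 4-(methoxymethoxy)-5-[8-(methoxymethoxy)-2,2-dimethyl-2H-chromen-6-yl]-3,5-dioxopentanoate; 13 3,3-dimethylpent-4-enoyl chloride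
Product: 14 methyl 2-(3,3-dimethylpent-4-enoyl)-4-(methoxymethoxy)-5-[8-(methoxymethoxy)-2,2-dimethyl-2H-chromen-6-yl]-3,5-dioxopentanoate (keto/enol mixture, used crude)
Conditions: MgCl2, pyridine, CH2Cl2, 0 °C to rt; cold aq. NaH2PO4 work-up
Reagents that add atoms: none
Why: C-acylation of a magnesium-chelated β-keto ester with an acid chloride (MgCl2/pyridine soft enolisation): C2 is the only position whose acylation product is again an acidic, chelating tricarbonyl, so reaction there is thermodynamically favoured over O-acylation or attack at the hindered, oxygen-bearing C4.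

Step 10
Reactants: 14 methyl 2-(3,3-dimethylpent-4-enoyl)-4-(methoxymethoxy)-5-[8-(methoxymethoxy)-2,2-dimethyl-2H-chromen-6-yl]-3,5-dioxopentanoate
Product: 15 methyl 2-(2,2-dimethylbut-3-en-1-yl)-5-(methoxymethoxy)-6-[8-(methoxymethoxy)-2,2-dimethyl-2H-chromen-6-yl]-4-oxo-4H-pyran-3-carboxylate
Conditions: Ph3P, CCl4, Et3N, THF, rt
Reagents that add atoms: none
Why: Neutral Ph3P/CCl4 cyclodehydration of a 1,3,5-tricarbonyl array to a 4-pyranone: a terminal enol oxygen is turned into an oxyphosphonium leaving group and displaced by the other terminal enol oxygen in a 6-endo addition–elimination, which bypasses the ester (no 2-pyranone) and, with Et3N taking up HCl, spares the MOM ethers.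

Step 11
Reactants: 15 methyl 2-(2,2-dimethylbut-3-en-1-yl)-5-(methoxymethoxy)-6-[8-(methoxymethoxy)-2,2-dimethyl-2H-chromen-6-yl]-4-oxo-4H-pyran-3-carboxylate; 16 N-methoxy-N-methylacetamide
Product: 18 5,7-dihydroxy-3-(methoxymethoxy)-2-[8-(methoxymethoxy)-2,2-dimethyl-2H-chromen-6-yl]-8-(2-methylbut-3-en-2-yl)-4H-chromen-4-one, via acetylated pyranone ester 17 (not isolated)
Conditions: LiN(i-Pr)2 (LDA, 1.2 equiv), THF, −78 °C; 16 (1.5 equiv), −78 to 0 °C; LiN(i-Pr)2 (LDA, 3 equiv), −78 °C to rt; aq. NH4Cl
Reagents that add atoms: none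
Why: Proposed new method: LDA removes a proton from the C2 methylene of 15 (flavone C8), the only acidic C–H, because the anion is delocalised through C2=C3 into both the ring carbonyl and the ester; this carbanion adds to the Weinreb amide 16 to form the C7–C8 bond, and on warming with more LDA the chelated adduct collapses to ketone 17, whose methyl group is deprotonated to a dienolate that attacks the neighbouring ester and forms the C5–C6 bond. Loss of methoxide and enolisation then give the aromatic 5,7-diol as its dilithium salt, which makes the sequence irreversible. The closest known reaction type is the tandem acylation–Claisen cyclisation of lithiated ortho-toluates with Weinreb amides or esters to 1,3-dihydroxynaphthalenes, together with the lateral lithiation of 2-alkyl-4-pyranones; what is new is the use of a 4-pyranone-3-carboxylate as the vinylogous toluate and of a neopentyl-type carbanion. Ring A closes in a 6-exo-trig mode (Claisen/Dieckmann type), the ester carbonyl being exocyclic to the forming ring. No stereocentre is created. The step needs site-selective deprotonation (secured by the single activated C–H), C- rather than O-acylation (secured by the amide electrophile, which also stops at the ketone stage) and C- rather than O-cyclisation of 17 (secured by excess LDA, which forms the terminal methyl dienolate), while the regiochemistry at C8 is fixed because the 1,1-dimethylallyl carbon is already attached.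

Step 12
Reactants: 18 5,7-dihydroxy-3-(methoxymethoxy)-2-[8-(methoxymethoxy)-2,2-dimethyl-2H-chromen-6-yl]-8-(2-methylbut-3-en-2-yl)-4H-chromen-4-one
Product: 19 Broussonol A
Conditions: HCl (3 M aq.), MeOH, 40 °C
Reagents that add atoms: none
Why: Acid-catalysed acetal exchange removes both MOM ethers (the enol-type 3-O ether fastest) under dilute HCl in methanol, conditions mild enough to leave the 2,2-dimethylchromene and the 1,1-dimethylallyl group ortho to the 7-OH uncyclised.

**Compound list**

1 | 3,4-dihydroxybenzaldehyde | O=Cc1ccc(O)c(O)c1 | starting material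
2 | 3-chloro-3-methylbut-1-yne | C#CC(C)(C)Cl | starting material
3 | 3-hydroxy-4-[(2-methylbut-3-yn-2-yl)oxy]benzaldehyde | O=Cc1ccc(OC(C)(C)C#C)c(O)c1 | intermediate
4 | 3-(methoxymethoxy)-4-[(2-methylbut-3-yn-2-yl)oxy]benzaldehyde | O=Cc1ccc(OC(C)(C)C#C)c(OCOC)c1 | intermediate
5 | 8-(methoxymethoxy)-2,2-dimethyl-2H-chromene-6-carbaldehyde | O=Cc1cc(OCOC)c2c(c1)C=CC(C)(C)O2 | intermediate
6 | methyl glycolate (methyl 2-hydroxyacetate) | COC(=O)CO | starting material
7 | methyl 2-(methoxymethoxy)acetate | COCOCC(=O)OC | intermediate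
8 | methyl acetate | COC(C)=O | starting material
9 | methyl 4-(methoxymethoxy)-3-oxobutanoate | COCOCC(=O)CC(=O)OC | intermediate
10 | methyl 5-hydroxy-4-(methoxymethoxy)-5-[8-(methoxymethoxy)-2,2-dimethyl-2H-chromen-6-yl]-3-oxopentanoate (syn/anti mixture, racemic) | COC(=O)CC(=O)C(OCOC)C(O)c1cc(OCOC)c2c(c1)C=CC(C)(C)O2 | intermediate
11 | methyl 4-(methoxymethoxy)-5-[8-(methoxymethoxy)-2,2-dimethyl-2H-chromen-6-yl]-3,5-dioxopentanoate (racemic, enolisable) | COC(=O)CC(=O)C(OCOC)C(=O)c1cc(OCOC)c2c(c1)C=CC(C)(C)O2 | intermediate
12 | 3,3-dimethylpent-4-enoic acid | C=CC(C)(C)CC(=O)O | starting material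
13 | 3,3-dimethylpent-4-enoyl chloride | C=CC(C)(C)CC(=O)Cl | intermediate
14 | methyl 2-(3,3-dimethylpent-4-enoyl)-4-(methoxymethoxy)-5-[8-(methoxymethoxy)-2,2-dimethyl-2H-chromen-6-yl]-3,5-dioxopentanoate (keto/enol mixture, sp3 centres unassigned) | COC(=O)C(C(=O)CC(C)(C)C=C)C(=O)C(OCOC)C(=O)c1cc(OCOC)c2c(c1)C=CC(C)(C)O2 | intermediate
15 | methyl 2-(2,2-dimethylbut-3-en-1-yl)-5-(methoxymethoxy)-6-[8-(methoxymethoxy)-2,2-dimethyl-2H-chromen-6-yl]-4-oxo-4H-pyran-3-carboxylate | COC(=O)c1c(CC(C)(C)C=C)oc(-c2cc(OCOC)c3c(c2)C=CC(C)(C)O3)c(OCOC)c1=O | intermediate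
16 | N-methoxy-N-methylacetamide | CC(=O)N(C)OC | starting material
17 | methyl 2-(4,4-dimethyl-2-oxohex-5-en-3-yl)-5-(methoxymethoxy)-6-[8-(methoxymethoxy)-2,2-dimethyl-2H-chromen-6-yl]-4-oxo-4H-pyran-3-carboxylate (racemic, not isolated) | COC(=O)c1c(C(C(C)=O)C(C)(C)C=C)oc(-c2cc(OCOC)c3c(c2)C=CC(C)(C)O3)c(OCOC)c1=O | intermediate
18 | 5,7-dihydroxy-3-(methoxymethoxy)-2-[8-(methoxymethoxy)-2,2-dimethyl-2H-chromen-6-yl]-8-(2-methylbut-3-en-2-yl)-4H-chromen-4-one | C=CC(C)(C)c1c(O)cc(O)c2c(=O)c(OCOC)c(-c3cc(OCOC)c4c(c3)C=CC(C)(C)O4)oc12 | intermediate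
19 | Broussonol A, 3,5,7-trihydroxy-2-(8-hydroxy-2,2-dimethyl-2H-chromen-6-yl)-8-(2-methylbut-3-en-2-yl)-4H-chromen-4-one (achiral) | C=CC(C)(C)c1c(O)cc(O)c2c(=O)c(O)c(-c3cc(O)c4c(c3)C=CC(C)(C)O4)oc12 | target

**Step count**

Total: 12 steps. Longest linear sequence: 9 steps (steps 1, 2, 3, 6, 7, 9, 10, 11, 12). Steps 4–5 and step 8 are side branches.

**Steps most likely to fail, with fallbacks**

Step 11 (key step, proposed new method). The hindered carbanion may act as a base toward 16 instead of adding to it. The ketone stage may close through its enolate oxygen onto the ester. Excess amide base may open the pyranone ring. The fallback brings ring A in preformed and sets the C8 substituent by a known aromatic Claisen rearrangement. It sets out from aldehyde 5 and comes back at target 19. Commercial 2',4',6'-trihydroxyacetophenone would be O-alkylated at its unchelated 4-hydroxyl with prenyl bromide (K2CO3, acetone) to 1-[2,6-dihydroxy-4-(3-methylbut-2-en-1-yloxy)phenyl]ethanone F1. One of the two equivalent chelated hydroxyls would then be capped (MOMCl, i-Pr2NEt) to give 1-[2-hydroxy-6-(methoxymethoxy)-4-(3-methylbut-2-en-1-yloxy)phenyl]ethanone F2. Claisen–Schmidt condensation of F2 with 5 (KOH, EtOH) should give (E)-1-[2-hydroxy-6-(methoxymethoxy)-4-(3-methylbut-2-en-1-yloxy)phenyl]-3-[8-(methoxymethoxy)-2,2-dimethyl-2H-chromen-6-yl]prop-2-en-1-one F3. Algar–Flynn–Oyamada oxidation (H2O2, NaOH, MeOH) should then give 3-hydroxy-5-(methoxymethoxy)-2-[8-(methoxymethoxy)-2,2-dimethyl-2H-chromen-6-yl]-7-(3-methylbut-2-en-1-yloxy)-4H-chromen-4-one F4. Heating F4 in N,N-diethylaniline at about 190 °C should move the prenyl group from O7 to C8 with allylic inversion. The para position C4a is blocked, and C8 is the ortho position usually preferred in 7-allyloxychromones; any C6 isomer would be separated. The product is 3,7-dihydroxy-5-(methoxymethoxy)-2-[8-(methoxymethoxy)-2,2-dimethyl-2H-chromen-6-yl]-8-(2-methylbut-3-en-2-yl)-4H-chromen-4-one F5. Removal of the MOM groups under the conditions of step 12 would give 19.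

Step 9. Acylation may occur at an enol oxygen or at C4 instead of C2, and the tricarbonyl product may be deacylated during isolation. The fallback delivers the acyl carbon at the amide oxidation level, so that only the C2 methylene can condense and ring closure needs no dehydration. It sets out from 13 and 11 and comes back at 15, bypassing steps 9 and 10. Acid chloride 13 and dimethylamine would give N,N,3,3-tetramethylpent-4-enamide F6. O-Methylation (Me2SO4) followed by NaOMe would give the amide acetal 1,1-dimethoxy-N,N,3,3-tetramethylpent-4-en-1-amine F7. Warming F7 with 11 in toluene should condense it at C2 with loss of methanol to the enaminone methyl 2-[1-(dimethylamino)-3,3-dimethylpent-4-en-1-ylidene]-4-(methoxymethoxy)-5-[8-(methoxymethoxy)-2,2-dimethyl-2H-chromen-6-yl]-3,5-dioxopentanoate F8. F8 is not isolated: the C5 enol oxygen adds to the aminovinyl carbon and dimethylamine is expelled to give 15. This is the established amide-acetal annulation of 1,3-dicarbonyl compounds to 4-pyranones.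

Step 10. The phosphonium reagent may activate the central instead of a terminal enol oxygen, so that chloride is captured in place of ring closure. Adventitious HCl may also strip a MOM group. The fallback closes the ring under acid, accepts loss of the protecting groups and puts them back. It sets out from 14 and comes back at 15. Treatment of 14 with p-TsOH·H2O in MeOH–toluene at 60 °C should effect the classical acid cyclodehydration of the triketone and cleave both MOM ethers. The product would be methyl 2-(2,2-dimethylbut-3-en-1-yl)-5-hydroxy-6-(8-hydroxy-2,2-dimethyl-2H-chromen-6-yl)-4-oxo-4H-pyran-3-carboxylate F9. Double O-alkylation of F9 (MOMCl, i-Pr2NEt, CH2Cl2) would return 15.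

**Further compounds**

F1 | step 11 | 1-[2,6-dihydroxy-4-(3-methylbut-2-en-1-yloxy)phenyl]ethanone | CC(=O)c1c(O)cc(OCC=C(C)C)cc1O
F2 | step 11 | 1-[2-hydroxy-6-(methoxymethoxy)-4-(3-methylbut-2-en-1-yloxy)phenyl]ethanone | CC(=O)c1c(O)cc(OCC=C(C)C)cc1OCOC
F3 | step 11 | (E)-1-[2-hydroxy-6-(methoxymethoxy)-4-(3-methylbut-2-en-1-yloxy)phenyl]-3-[8-(methoxymethoxy)-2,2-dimethyl-2H-chromen-6-yl]prop-2-en-1-one | COCOc1cc(OCC=C(C)C)cc(O)c1C(=O)/C=C/c1cc(OCOC)c2c(c1)C=CC(C)(C)O2
F4 | step 11 | 3-hydroxy-5-(methoxymethoxy)-2-[8-(methoxymethoxy)-2,2-dimethyl-2H-chromen-6-yl]-7-(3-methylbut-2-en-1-yloxy)-4H-chromen-4-one | COCOc1cc(OCC=C(C)C)cc2oc(-c3cc(OCOC)c4c(c3)C=CC(C)(C)O4)c(O)c(=O)c12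
F5 | step 11 | 3,7-dihydroxy-5-(methoxymethoxy)-2-[8-(methoxymethoxy)-2,2-dimethyl-2H-chromen-6-yl]-8-(2-methylbut-3-en-2-yl)-4H-chromen-4-one | C=CC(C)(C)c1c(O)cc(OCOC)c2c(=O)c(O)c(-c3cc(OCOC)c4c(c3)C=CC(C)(C)O4)oc12
F6 | step 9 | N,N,3,3-tetramethylpent-4-enamide | C=CC(C)(C)CC(=O)N(C)C
F7 | step 9 | 1,1-dimethoxy-N,N,3,3-tetramethylpent-4-en-1-amine | C=CC(C)(C)CC(OC)(OC)N(C)C
F8 | step 9 | methyl 2-[1-(dimethylamino)-3,3-dimethylpent-4-en-1-ylidene]-4-(methoxymethoxy)-5-[8-(methoxymethoxy)-2,2-dimethyl-2H-chromen-6-yl]-3,5-dioxopentanoate | COC(=O)C(=C(CC(C)(C)C=C)N(C)C)C(=O)C(OCOC)C(=O)c1cc(OCOC)c2c(c1)C=CC(C)(C)O2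
F9 | step 10 | methyl 2-(2,2-dimethylbut-3-en-1-yl)-5-hydroxy-6-(8-hydroxy-2,2-dimethyl-2H-chromen-6-yl)-4-oxo-4H-pyran-3-carboxylate | COC(=O)c1c(CC(C)(C)C=C)oc(-c2cc(O)c3c(c2)C=CC(C)(C)O3)c(O)c1=O
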